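The readings are calculated for substances that don't exist, noise included.

The vessel is closed and stirred, and we read target in it, counted as a fraction of the charge of starting material.

| flask | starting material | target | time |
|---|---|---|---|
| green | 100 mM |  |  |
| amber | 50.0 mM |  |  |
| red | 100 mM | 50.0 mM |  |
| teal | 50.0 mM |  |  |
| violet | 100 mM |  | 6.4 h |

| run | time / h | [target] / mM |
|---|---|---|
| green run | 0.40 | 30.8 |
| green run | 0.80 | 33.6 |
| green run | 1.2 | 35.1 |
| green run | 1.6 | 35.7 |
| green run | 2.0 | 36.1 |
| green run | 2.4 | 36.6 |
| green run | 2.8 | 36.5 |
| green run | 3.2 | 36.9 |
| amber run | 0.40 | 14.5 |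
| amber run | 0.80 | 17.1 |
| amber run | 1.2 | 18.0 |
| amber run | 1.6 | 18.7 |
| amber run | 2.0 | 18.6 |
| amber run | 2.4 | 19.1 |
| amber run | 2.8 | 19.8 |
| amber run | 3.2 | 19.3 |
| red run | 0.40 | 81.0 |
| red run | 0.80 | 83.9 |
| red run | 1.2 | 84.9 |
| red run | 1.6 | 85.8 |
| red run | 2.0 | 86.8 |
| red run | 2.4 | 86.9 |
| red run | 2.8 | 86.8 |
| red run | 3.2 | 86.9 |
| teal run | 0.40 | 14.3 |
| teal run | 0.80 | 16.8 |
| teal run | 1.2 | 17.8 |
| teal run | 1.6 | 19.3 |
| teal run | 2.0 | 19.1 |
| teal run | 2.4 | 19.4 |
| teal run | 2.8 | 19.6 |
| teal run | 3.2 | 19.4 |

(standard deviation of a reading: 0.3 mM)

- Overall: starting material -> target.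
- Constant volume, constant temperature.
- An order is taken over about fifteen percent of the charge, up and down.

- apparent order in [starting material] of the starting rate, round the charge of the green run (the rate where two percent of its starting material have turned into target) (one fixed amount of target, the same in the runs compared)
- target in the violet run at 6.4 h, as a share of the starting material charged

We write the balance of the starting material: each part of the charge either stands as target or stands elsewhere. We read the tables at their last row. At 3.2 h the green run holds 36.9% of its charge as target. We call this the plateau share: target made late in a run, as a fraction of the charge. So 63.1% of the green charge stands elsewhere at that time.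

The red run started with target added, and it has made 36.9% of its charge, the same reading as green. The amber and teal runs, at the smaller charge, read 38.6% and 38.8%, a little more than green.

Now the first row. The green run already stands at 83.5% of its last reading at 0.40 h, so the point where two percent of its charge have turned lies before the first sample. We take no order from these readings.

For the violet run, charged like green, we add the last gain of green, 0.300 mM over 0.800 h, once more. This is our own rough step, and that gain is of the size of the scatter of one reading, 0.3 mM. It gives 37.2%.

The forecast gives 37.2% and an order of 1.8, on the ground that “The tail is hyperbolic, not exponential”.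

The violet run gives 37.9%, and the order comes to 1.3, lower than the forecast's.

    2 starting material ⇌ intermediate + starting material (49.32 M⁻¹ h⁻¹, 34.56 M⁻¹ h⁻¹)
    intermediate → target (89.64 h⁻¹)
    2 starting material → homo dimer (48.24 M⁻¹ h⁻¹)
    starting material → target (0.2614 h⁻¹)

Where the same amount of target stands, the green run goes at 280 mM h⁻¹ and the amber run at 97 mM h⁻¹. The violet value lies 1.00 percentage point above the plateau share read in the green run. Put on the amber charge, the plateau share gives 18.4 mM, and the last amber reading is 19.3 mM. Target made in the amber run comes to a quarter of its charge at 0.270 h, earlier than its first sample at 0.40 h.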